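## Structural features

The target is a C–C-linked biflavonoid, (2S)-2,3-dihydrorobustaflavone. A (2S)-naringenin unit (ring A = 5,7-dihydroxybenzo ring, ring C = dihydropyranone with O1, C2, C3, C4, ring B = 4′-hydroxyphenyl on C2) is bonded through C3′ of ring B to C6″ of an apigenin unit (ring D = 5″,7″-dihydroxybenzo ring, ring E = pyranone, ring F = 4‴-hydroxyphenyl). The biaryl bond C3′–C6″ carries three ortho oxygen substituents (O4′, O5″, O7″), and C6″ has to be told apart from the electronically similar C8″. C2 is the only stereocentre, so no neighbouring centre can relay information to it and a catalyst or reagent must set it. C2 is also fragile: it is benzylic, β to the C4 ketone and bonded to an aryloxy leaving group, so base opens ring C to the 2′-hydroxychalcone and recloses it with loss of configuration. The two C6–C3–C6 units differ only in the oxidation level of C2–C3, which excludes any late redox adjustment that cannot tell ring C from ring E, and the six phenols make the final compound sensitive to air and base. The real difficulty is therefore that a hindered, regiodefined biaryl bond, which needs hot basic coupling conditions, must coexist with a base-labile stereocentre. The key step exploits the fact that C2 of ring C is the unsubstituted β-carbon of a chromone enone, whereas C2″ of ring E is β,β-disubstituted: an aryl group carrying the whole flavone unit can be added enantioselectively to C2 of a simple 5,7-dioxygenated chromone, so that the C2–C1′ bond and the stereocentre are made together, last, and under neutral conditions.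

## Logic of the disconnections

11 ⇒ 10. The six phenolic O–H bonds are traced back to six O–benzyl bonds. Benzyl is chosen because it falls off by neutral hydrogenolysis, the one deprotection that does not threaten C2. The forward step must spare C2″=C3″ of ring E and the benzylic C2–O1 bond.

10 ⇒ 7 + 9 (key). The C2–C1′ bond between ring C and ring B is cut. In one sentence, the route is an enantioselective rhodium-catalysed conjugate addition of the flavone-bearing arylboronic acid 7 to chromone 9. The chiral flavanone half collapses to an achiral chromone made in one step, the stereocentre has to survive no other C–C bond formation, and the biaryl problem is confined to the robust, achiral 7. The forward step must select one enantioface of 9, must choose the enone of 9 over the enone in ring E of 7, and must outrun protodeboronation of 7.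

9 ⇒ 8. Two O–benzyl bonds are cut; the gain is a purchasable chromone. The forward step must alkylate the hydrogen-bonded 5-hydroxyl as well.

7 ⇒ 6. The C1′–B bond is traced back to a C1′–Cl bond. A chloride is inert while the biaryl bond is formed and becomes the boron handle afterwards, so ring B needs no protecting group for boron. The forward step needs a catalyst that activates an electron-rich aryl chloride.

6 ⇒ 4 + 5. The biaryl bond C3′–C6″ is cut. It is made between two achiral, base-stable partners, with the regiochemistry fixed by the iodine on C6″ and ring B arriving as a monocyclic boronic acid. The forward step must form a tri-ortho-substituted biaryl and must choose C–I over C–Cl.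

4 ⇒ 3. The O5″–benzyl bond is cut. Capping O5″ removes a chelating 5-hydroxy-4-keto site before the metal-catalysed steps. The forward step must break the intramolecular hydrogen bond.

3 ⇒ 2. The C6″–I bond is cut. The free 5″-hydroxyl is used as the element that steers the electrophile to C6″ and away from C8″. The forward step must be a mild, buffered iodination.

2 ⇒ 1. The O7″– and O4‴–benzyl bonds are cut. A cheap natural flavone supplies rings D, E and F intact. The forward step relies on the low reactivity of the chelated 5″-hydroxyl.

## Other disconnections considered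

Alternative 1: the first plan that comes to mind cuts the biaryl bond C3′–C6″ between two finished halves. The forward key step would be a Suzuki–Miyaura coupling of the (2S)-flavanone 3′-boronate A1 with iodide 4 to give 10. The chosen plan is preferred because A1 already contains C2, and the hot aqueous base that a tri-ortho-substituted coupling needs is exactly the condition under which ring C opens by β-elimination of the aryloxide and recloses racemically. A1 would in any case need its own asymmetric flavanone synthesis, so no step is saved.

Alternative 2: a biomimetic cut of the same C3′–C6″ bond with no prefunctionalisation. The forward key step would be an oxidative phenol cross-coupling of (S)-naringenin A2 with apigenin 1, giving 11 in one step. The chosen plan is preferred because nothing in the substrates distinguishes C6″ from C8″ or either of them from C6 and C8 of ring A in A2. The 3′,8″-linked isomer A3 and homodimers are therefore expected alongside 11, and the oxidant can also dehydrogenate C2–C3. The step economy does not compensate for the lack of any controlling element.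

Alternative 3: a cut of the O1–C2 bond, leading to the chalcone–flavone hybrid A4. The forward key step would be an enantioselective 6-endo-trig oxa-Michael cyclisation of A4 to 11, dynamic in principle because chalcone and flavanone interconvert. The chosen plan is preferred for three reasons. A 2′,4′,6′-trioxygenated chalcone cyclises spontaneously through either ortho hydroxyl, so an uncatalysed racemic pathway competes. The equilibrium that would make the step dynamic is also the racemisation pathway of the product. The catalytic versions with the best precedent need an extra activating ester on the α-carbon, which costs steps for its introduction and removal, whereas the conjugate addition forms a C–C bond irreversibly under catalyst control.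

Key step: step 7

Remark: the target SMILES fixes no configuration for the C3′–C6″ axis; with three small ortho oxygen substituents the axis is taken as freely rotating, so C2 is the only stereochemical element to control; 1, 5 and 8 are taken as purchasable.

## Route

Step 1
Reactants: 1 apigenin (5,7-dihydroxy-2-(4-hydroxyphenyl)-4H-chromen-4-one)
Product: 2 7-(benzyloxy)-2-[4-(benzyloxy)phenyl]-5-hydroxy-4H-chromen-4-one
Conditions: BnBr (2.2 equiv), K2CO3, DMF, 25 to 50 °C
Reagents that add atoms: benzyl bromide, BrCc1ccccc1
Why: Williamson ether synthesis; the 5″-hydroxyl is locked in a hydrogen bond to the C4″ carbonyl and is the least acidic and least nucleophilic phenol, so two equivalents of halide at moderate temperature should alkylate only O7″ and O4‴.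

Step 2
Reactants: 2 7-(benzyloxy)-2-[4-(benzyloxy)phenyl]-5-hydroxy-4H-chromen-4-one
Product: 3 7-(benzyloxy)-2-[4-(benzyloxy)phenyl]-5-hydroxy-6-iodo-4H-chromen-4-one
Conditions: BnMe3N+ ICl2− (1.1 equiv), CaCO3, CH2Cl2/MeOH (5:2), 25 °C
Reagents that add atoms: benzyltrimethylammonium dichloroiodate, C[N+](C)(C)Cc1ccccc1.Cl[I-]Cl
Why: Electrophilic aromatic iodination of a phenol; the free 5″-hydroxyl directs to its only open ortho carbon, C6″, which is the regiochemistry known for 5-hydroxy-7-alkoxyflavones with this reagent, while C8″ (para to O5″, flanked by O1″ and O7″) and ring F (conjugated to the pyranone) should react more slowly; CaCO3 takes up the HCl so that the benzyl ethers survive.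

Step 3
Reactants: 3 7-(benzyloxy)-2-[4-(benzyloxy)phenyl]-5-hydroxy-6-iodo-4H-chromen-4-one
Product: 4 5,7-bis(benzyloxy)-2-[4-(benzyloxy)phenyl]-6-iodo-4H-chromen-4-one
Conditions: BnBr (2 equiv), K2CO3, DMF, 70 °C
Reagents that add atoms: benzyl bromide, BrCc1ccccc1
Why: Williamson ether synthesis under forcing conditions, which breaks the chelate; capping O5″ removes an acidic, metal-binding 5-hydroxy-4-keto site before the palladium and rhodium steps.

Step 4
Reactants: 4 5,7-bis(benzyloxy)-2-[4-(benzyloxy)phenyl]-6-iodo-4H-chromen-4-one; 5 [2-(benzyloxy)-5-chlorophenyl]boronic acid (1.3 equiv)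
Product: 6 5,7-bis(benzyloxy)-6-[2-(benzyloxy)-5-chlorophenyl]-2-[4-(benzyloxy)phenyl]-4H-chromen-4-one
Conditions: Pd(PPh3)4 (5 mol%), K3PO4, 1,4-dioxane/H2O (4:1), 90 °C
Reagents that add atoms: none
Why: Suzuki–Miyaura coupling; zerovalent palladium with triphenylphosphine inserts into the C6″–I bond and leaves the electron-rich C–Cl bonds of 5 and 6 untouched, and coupling of 6-iodo-5,7-dialkoxyflavones with 2-alkoxyarylboronic acids to tri-ortho-substituted biaryls is a known reaction type; no stereocentre is present, so heat and base do no harm.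

Step 5
Reactants: 6 5,7-bis(benzyloxy)-6-[2-(benzyloxy)-5-chlorophenyl]-2-[4-(benzyloxy)phenyl]-4H-chromen-4-one
Product: 7 {4-(benzyloxy)-3-[5,7-bis(benzyloxy)-2-[4-(benzyloxy)phenyl]-4-oxo-4H-chromen-6-yl]phenyl}boronic acid
Conditions: B2(OH)4 (3 equiv), chloro(XPhos)[2-(2′-amino-1,1′-biphenyl)]palladium (second-generation XPhos palladacycle, 2 mol%), XPhos (4 mol%), KOAc, EtOH/THF, 80 °C; aqueous work-up
Reagents that add atoms: tetrahydroxydiboron, OB(O)B(O)O
Why: Miyaura borylation of an aryl chloride with tetrahydroxydiboron; the bulky, electron-rich biarylphosphine enables oxidative addition into the deactivated C1′–Cl bond, KOAc is too weak a base to drive Suzuki coupling of 7 with remaining 6, and the free boronic acid needed for step 7 is obtained directly.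

Step 6
Reactants: 8 5,7-dihydroxy-4H-chromen-4-one
Product: 9 5,7-bis(benzyloxy)-4H-chromen-4-one
Conditions: BnBr (2.5 equiv), K2CO3, DMF, 80 °C
Reagents that add atoms: benzyl bromide, BrCc1ccccc1
Why: Twofold Williamson ether synthesis; the higher temperature is needed for the chelated 5-hydroxyl, and carbonate in DMF does not open the pyranone ring.

Step 7
Reactants: 7 {4-(benzyloxy)-3-[5,7-bis(benzyloxy)-2-[4-(benzyloxy)phenyl]-4-oxo-4H-chromen-6-yl]phenyl}boronic acid (1.0 equiv); 9 5,7-bis(benzyloxy)-4H-chromen-4-one (1.5 equiv)
Product: 10 (2S)-5,7-bis(benzyloxy)-2-{4-(benzyloxy)-3-[5,7-bis(benzyloxy)-2-[4-(benzyloxy)phenyl]-4-oxo-4H-chromen-6-yl]phenyl}-2,3-dihydro-4H-chromen-4-one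
Conditions: [Rh(OH)(cod)]2 (2.5 mol%), (S)-MeO-F12-BIPHEP [(S)-2,2′-bis[bis(3,4,5-trifluorophenyl)phosphino]-6,6′-dimethoxy-1,1′-biphenyl, 5.5 mol%], toluene/H2O (10:1), 30 °C
Reagents that add atoms: none
Why: This is a Hayashi–Miyaura reaction, the rhodium-catalysed asymmetric 1,4-addition of an arylboronic acid to an enone, a reaction type known for chromones. The aryl group of 7 passes from boron to the hydroxo complex of monovalent rhodium, C2=C3 of 9 coordinates and inserts into the Rh–aryl bond by syn carbometalation, and the resulting oxa-π-allyl rhodium enolate is protonated by water, which releases 10 and regenerates Rh–OH. No ring is closed: the step joins C1′ of ring B to C2 of a preformed ring C. The C2 stereocentre is set in the insertion by the C2-symmetric bisphosphine, which lets the planar chromone bind with only one enantioface towards the aryl group; by analogy with the (S)-BINAP/2-cyclohexenone model the (S)-ligand should give (2S), and the antipodal ligand is used should the sense prove opposite. Chemoselectivity between the two enones comes from the substrate, because C2″ of ring E in 7 and 10 is β,β-disubstituted and conjugated to ring F and so resists insertion, whereas C2 of 9 bears only hydrogen. The electron-poor ligand is chosen because the 5,7-dialkoxy pattern makes 9 a weak acceptor; it should speed insertion relative to protodeboronation of the valuable 7, which is the limiting reagent. The near-neutral two-phase medium and the benzyl caps on O5 and O4′ suppress β-aryloxy elimination from the rhodium enolate and retro-oxa-Michael opening of 10, the two pathways that would erode the new stereocentre. Because the step follows every base-mediated operation, C2 never meets base.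

Step 8
Reactants: 10 (2S)-5,7-bis(benzyloxy)-2-{4-(benzyloxy)-3-[5,7-bis(benzyloxy)-2-[4-(benzyloxy)phenyl]-4-oxo-4H-chromen-6-yl]phenyl}-2,3-dihydro-4H-chromen-4-one
Product: 11 (2S)-5,7-dihydroxy-2-{4-hydroxy-3-[5,7-dihydroxy-2-(4-hydroxyphenyl)-4-oxo-4H-chromen-6-yl]phenyl}-2,3-dihydro-4H-chromen-4-one (CNP0277421.1)
Conditions: H2 (1 atm), 10% Pd/C, THF/MeOH (1:1) with 1% AcOH, 25 °C, stopped when hydrogen uptake ends
Reagents that add atoms: none
Why: Catalytic hydrogenolysis of six aryl benzyl ethers, which should be cleaved much faster than the vinylogous-ester C2″=C3″ bond of ring E is saturated or the C2–O1 bond is broken; the slightly acidified neutral medium keeps all phenols protonated, so ring C should not open and C2 should stay (S).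

## Compound list

1 | apigenin, 5,7-dihydroxy-2-(4-hydroxyphenyl)-4H-chromen-4-one | O=c1cc(-c2ccc(O)cc2)oc2cc(O)cc(O)c12 | starting material
2 | 7-(benzyloxy)-2-[4-(benzyloxy)phenyl]-5-hydroxy-4H-chromen-4-one | O=c1cc(-c2ccc(OCc3ccccc3)cc2)oc2cc(OCc3ccccc3)cc(O)c12 | intermediate
3 | 7-(benzyloxy)-2-[4-(benzyloxy)phenyl]-5-hydroxy-6-iodo-4H-chromen-4-one | O=c1cc(-c2ccc(OCc3ccccc3)cc2)oc2cc(OCc3ccccc3)c(I)c(O)c12 | intermediate
4 | 5,7-bis(benzyloxy)-2-[4-(benzyloxy)phenyl]-6-iodo-4H-chromen-4-one | O=c1cc(-c2ccc(OCc3ccccc3)cc2)oc2cc(OCc3ccccc3)c(I)c(OCc3ccccc3)c12 | intermediate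
5 | [2-(benzyloxy)-5-chlorophenyl]boronic acid | OB(O)c1cc(Cl)ccc1OCc1ccccc1 | starting material
6 | 5,7-bis(benzyloxy)-6-[2-(benzyloxy)-5-chlorophenyl]-2-[4-(benzyloxy)phenyl]-4H-chromen-4-one | O=c1cc(-c2ccc(OCc3ccccc3)cc2)oc2cc(OCc3ccccc3)c(-c3cc(Cl)ccc3OCc3ccccc3)c(OCc3ccccc3)c12 | intermediate
7 | {4-(benzyloxy)-3-[5,7-bis(benzyloxy)-2-[4-(benzyloxy)phenyl]-4-oxo-4H-chromen-6-yl]phenyl}boronic acid | O=c1cc(-c2ccc(OCc3ccccc3)cc2)oc2cc(OCc3ccccc3)c(-c3cc(B(O)O)ccc3OCc3ccccc3)c(OCc3ccccc3)c12 | intermediate
8 | 5,7-dihydroxy-4H-chromen-4-one | O=c1ccoc2cc(O)cc(O)c12 | starting material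
9 | 5,7-bis(benzyloxy)-4H-chromen-4-one | O=c1ccoc2cc(OCc3ccccc3)cc(OCc3ccccc3)c12 | intermediate
10 | (2S)-5,7-bis(benzyloxy)-2-{4-(benzyloxy)-3-[5,7-bis(benzyloxy)-2-[4-(benzyloxy)phenyl]-4-oxo-4H-chromen-6-yl]phenyl}-2,3-dihydro-4H-chromen-4-one | O=C1C[C@@H](c2ccc(OCc3ccccc3)c(-c3c(OCc4ccccc4)cc4oc(-c5ccc(OCc6ccccc6)cc5)cc(=O)c4c3OCc3ccccc3)c2)Oc2cc(OCc3ccccc3)cc(OCc3ccccc3)c21 | intermediate
11 | (2S)-5,7-dihydroxy-2-{4-hydroxy-3-[5,7-dihydroxy-2-(4-hydroxyphenyl)-4-oxo-4H-chromen-6-yl]phenyl}-2,3-dihydro-4H-chromen-4-one | O=C1C[C@@H](c2ccc(O)c(-c3c(O)cc4oc(-c5ccc(O)cc5)cc(=O)c4c3O)c2)Oc2cc(O)cc(O)c21 | target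

## Step count and least certain steps

Total step count: 8. Longest linear sequence: 7 steps (steps 1, 2, 3, 4, 5, 7, 8, from 1); step 6 is a one-step branch.

Step 7 (key). The most likely failure is protodeboronation of 7 outrunning insertion, because 9 is an electron-rich and therefore weak acceptor. Partial loss of enantiopurity through reversible opening of ring C at the rhodium enolate stage is the second concern. The fallback sets out from 7 and 9 and returns to the route at 10. The C2–C1′ bond is first made without stereocontrol by conjugate addition under Pd(OCOCF3)2/2,2′-bipyridine (divalent palladium, AcOH/THF/H2O, 60 °C), which gives the racemic hexabenzyl flavanone F1. The stereocentre is then selected by kinetic resolution under Noyori transfer hydrogenation with RuCl(p-cymene)[(R,R)-TsDPEN] and HCO2H/Et3N. This should reduce the (2R)-ketone to the cis-(2R,4R)-chroman-4-ol F2 and leave (2S)-configured 10, which is separated from F2 by chromatography. The ring E carbonyl is a vinylogous ester and is not expected to be reduced.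

Step 2. The most likely failure is competing iodination at C8″ or double iodination, since both carbons are activated by two oxygen substituents and the isomers would be hard to separate. The fallback sets out from 2 and 5 and returns at 6, bypassing steps 2 to 4. Boronic acid 5 is transmetalated with K2CO3 onto the sulfone-bridged bismacycle tosylate [Bi(C6H4SO2C6H4)(OTs)] to give the aryl bismacycle 10-[2-(benzyloxy)-5-chlorophenyl]-10H-dibenzo[b,e][1,4]thiabismine 5,5-dioxide F3, which contains trivalent bismuth. Oxidation with mCPBA gives a pentavalent bismuth species that binds phenol 2 through O5″. Ligand coupling then delivers the aryl group to the ortho carbon of the bound phenol; the only free one is C6″, the other being the ring-fusion carbon C4a″. This gives the 5-hydroxy biaryl 7-(benzyloxy)-6-[2-(benzyloxy)-5-chlorophenyl]-2-[4-(benzyloxy)phenyl]-5-hydroxy-4H-chromen-4-one F4, and benzylation (BnBr, K2CO3, DMF, 70 °C) gives 6.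

Step 4. The most likely failure is slow transmetalation and reductive elimination at the doubly ortho-substituted C6″, so that protodeboronation of 5 and hydrodeiodination of 4 take over. The fallback sets out from 4 and returns at 6 with inverted polarity. Zinc insertion (Zn dust, LiCl, THF, 40 °C), assisted by the two ortho benzyloxy groups, gives {5,7-bis(benzyloxy)-2-[4-(benzyloxy)phenyl]-4-oxo-4H-chromen-6-yl}zinc iodide F5. Negishi coupling of F5 with purchased 1-(benzyloxy)-2-bromo-4-chlorobenzene (Pd2(dba)3/SPhos, THF, 50 °C) gives 6. Arylzinc reagents transmetalate quickly at hindered centres and are not protonated in the anhydrous medium.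

Step 5. The most likely failure is incomplete conversion caused by poor solubility of 6 in ethanol, accompanied by hydrodechlorination and by losses on isolating a free boronic acid. The fallback sets out from 6 and returns at 7. Borylation with B2pin2 (Pd2(dba)3/XPhos, KOAc, 1,4-dioxane, 100 °C) gives the pinacol boronate 5,7-bis(benzyloxy)-6-[2-(benzyloxy)-5-(4,4,5,5-tetramethyl-1,3,2-dioxaborolan-2-yl)phenyl]-2-[4-(benzyloxy)phenyl]-4H-chromen-4-one F6, which can be purified on silica. NaIO4/NH4OAc in acetone/H2O then removes the diol oxidatively and releases 7.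

Step 8. The most likely failure is over-reduction, either saturation of C2″=C3″ in ring E or hydrogenolysis of the benzylic C2–O1 bond, together with slow cleavage at the hindered O5″ that prolongs exposure. The fallback sets out from 10 and arrives at 11 without any reduction. The ethers are cleaved heterolytically with BCl3 in CH2Cl2 at −78 °C, with pentamethylbenzene as a trap for the benzyl cation, followed by a methanol quench. The low temperature is meant to keep the Lewis acid from opening ring C. This fallback makes no new compound.

## Further compounds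

F1 | step 7 | rac-5,7-bis(benzyloxy)-2-{4-(benzyloxy)-3-[5,7-bis(benzyloxy)-2-[4-(benzyloxy)phenyl]-4-oxo-4H-chromen-6-yl]phenyl}-2,3-dihydro-4H-chromen-4-one | O=C1CC(c2ccc(OCc3ccccc3)c(-c3c(OCc4ccccc4)cc4oc(-c5ccc(OCc6ccccc6)cc5)cc(=O)c4c3OCc3ccccc3)c2)Oc2cc(OCc3ccccc3)cc(OCc3ccccc3)c21
F2 | step 7 | (2R,4R)-5,7-bis(benzyloxy)-2-{4-(benzyloxy)-3-[5,7-bis(benzyloxy)-2-[4-(benzyloxy)phenyl]-4-oxo-4H-chromen-6-yl]phenyl}-3,4-dihydro-2H-chromen-4-ol | O[C@@H]1C[C@H](c2ccc(OCc3ccccc3)c(-c3c(OCc4ccccc4)cc4oc(-c5ccc(OCc6ccccc6)cc5)cc(=O)c4c3OCc3ccccc3)c2)Oc2cc(OCc3ccccc3)cc(OCc3ccccc3)c12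
F3 | step 2 | 10-[2-(benzyloxy)-5-chlorophenyl]-10H-dibenzo[b,e][1,4]thiabismine 5,5-dioxide | O=S1(=O)c2ccccc2[Bi](c2cc(Cl)ccc2OCc2ccccc2)c2ccccc12
F4 | step 2 | 7-(benzyloxy)-6-[2-(benzyloxy)-5-chlorophenyl]-2-[4-(benzyloxy)phenyl]-5-hydroxy-4H-chromen-4-one | O=c1cc(-c2ccc(OCc3ccccc3)cc2)oc2cc(OCc3ccccc3)c(-c3cc(Cl)ccc3OCc3ccccc3)c(O)c12
F5 | step 4 | {5,7-bis(benzyloxy)-2-[4-(benzyloxy)phenyl]-4-oxo-4H-chromen-6-yl}zinc iodide | O=c1cc(-c2ccc(OCc3ccccc3)cc2)oc2cc(OCc3ccccc3)c([Zn]I)c(OCc3ccccc3)c12
F6 | step 5 | 5,7-bis(benzyloxy)-6-[2-(benzyloxy)-5-(4,4,5,5-tetramethyl-1,3,2-dioxaborolan-2-yl)phenyl]-2-[4-(benzyloxy)phenyl]-4H-chromen-4-one | O=c1cc(-c2ccc(OCc3ccccc3)cc2)oc2cc(OCc3ccccc3)c(-c3cc(B4OC(C)(C)C(C)(C)O4)ccc3OCc3ccccc3)c(OCc3ccccc3)c12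
F0 | step 8 | none | none
A1 | alternative 1 | (2S)-5,7-bis(benzyloxy)-2-[4-(benzyloxy)-3-(4,4,5,5-tetramethyl-1,3,2-dioxaborolan-2-yl)phenyl]-2,3-dihydro-4H-chromen-4-one | O=C1C[C@@H](c2ccc(OCc3ccccc3)c(B3OC(C)(C)C(C)(C)O3)c2)Oc2cc(OCc3ccccc3)cc(OCc3ccccc3)c21
A2 | alternative 2 | (S)-naringenin, (2S)-5,7-dihydroxy-2-(4-hydroxyphenyl)-2,3-dihydro-4H-chromen-4-one | O=C1C[C@@H](c2ccc(O)cc2)Oc2cc(O)cc(O)c21
A3 | alternative 2 | (2S)-5,7-dihydroxy-2-{4-hydroxy-3-[5,7-dihydroxy-2-(4-hydroxyphenyl)-4-oxo-4H-chromen-8-yl]phenyl}-2,3-dihydro-4H-chromen-4-one (3′,8″-linked isomer) | O=C1C[C@@H](c2ccc(O)c(-c3c(O)cc(O)c4c(=O)cc(-c5ccc(O)cc5)oc34)c2)Oc2cc(O)cc(O)c21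
A4 | alternative 3 | (E)-3-{4-hydroxy-3-[5,7-dihydroxy-2-(4-hydroxyphenyl)-4-oxo-4H-chromen-6-yl]phenyl}-1-(2,4,6-trihydroxyphenyl)prop-2-en-1-one | O=C(/C=C/c1ccc(O)c(-c2c(O)cc3oc(-c4ccc(O)cc4)cc(=O)c3c2O)c1)c1c(O)cc(O)cc1O
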